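## Analysis of the target

Target 20 consists of two 4-(4-hydroxyphenyl)-3,4-dihydrocoumarin (chroman-2-one) units joined by a C3–C3' single bond; the ring A lactone is fused to a 5,7-dihydroxybenzo ring and the ring B lactone to a fully oxygenated 5',6',7',8'-tetrahydroxybenzo ring. The four contiguous stereocentres C4, C3, C3' and C4' are 4S,3R,3'S,4'R, with H3 and H4 cis within each lactone. The two halves are related as object and mirror image, so the compound would be meso if the two benzo rings were equal, and its chirality rests only on the difference between ring A and ring B. The sensitive groups are the two aryl lactones (acyl donors), the epimerisable C3/C3' centres held in the crowded cis arrangement, the acid-labile doubly benzylic C4/C4' positions on very electron-rich rings, and the tetrahydroxy ring B, which oxidises in air. The difficulty is to set four adjacent centres with two cis relationships that equilibration will not give, to build two nearly identical halves with opposite absolute sense, and to free the octaphenol only at the end. The strategy rests on C2–C3–C3'–C2', a 2,3-disubstituted succinic acid unit: removing its two C–H bonds gives a Z alkene, and removing the two carboxyl carbons as well gives an alkyne C3≡C3'. Both lactone carbonyls C2 and C2' can therefore come from two molecules of carbon dioxide 14 added across the alkyne of 13, in which C4 and C4' are propargylic diarylmethine centres.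

## Retrosynthetic reasoning

**20 ⇒ 19.** The C3–H and C3'–H bonds are removed to give the (Z)-alkylidene bis-lactone 19. A syn addition to the Z alkene gives the meso-like C3/C3' pair in one operation. The forward step must deliver both hydrogens to the face opposite the two 4-aryl groups without moving the double bond into a ring.

**19 ⇒ 16.** The two lactone C–O bonds (O1–C2 and O1'–C2') are cut and the phenols are returned to methyl ethers, which leads to maleic anhydride 16. The anhydride is the form in which a cis diacid on a tetrasubstituted alkene is stable, and its five-membered ring holds the Z geometry. The forward step must cleave ten methyl ethers and close two six-membered lactones without disturbing C4 and C4'.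

**16 ⇒ 13 + 14 (two molecules).** The C2–C3 and C2'–C3' bonds are cut. These are the only skeletal bonds to carbons that bear no aryl group. Cutting them leaves alkyne 13 and turns the C3/C3' stereochemistry into a question of alkene geometry. The hindered C3–C3' bond between two stereocentres never has to be made, because it is the alkyne. The forward reaction must add two carboxyl units, one molecule of 14 at each alkyne carbon, syn across a hindered internal alkyne and leave the propargylic centres alone.

**13 ⇒ 10 + 12.** The triple bond itself is cut (alkyne metathesis). Each half is then the same kind of compound, a methyl-capped 1,1-diarylpropyne, so one asymmetric reaction run with mirror-image ligands serves both centres. Cutting instead between an alkyne carbon and C4' would require an enantioselective alkynylation of a diarylmethyl cation, for which no equally dependable reaction exists. The price is a statistical coupling. The symmetric by-products differ from 13 in their number of methoxy groups and should separate easily.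

**10 ⇒ 6 and 12 ⇒ 8.** The methyl caps are removed. The terminal alkynes are what the asymmetric step requires.

**6 ⇒ 4 + 5 and 8 ⇒ 4 + 7.** The aryl–carbon bonds C4–C4a and C4'–C4a' are cut. Both arenes are symmetric and electron-rich: 5 has three equal positions and 7 has only one free position, so no regiochemical question arises. The electrophile 4 is common to both halves and reacts through a planar intermediate, so it can be racemic. A chiral copper catalyst has to choose the face.

**4 ⇒ 1 + 2.** The propargylic C–C bond is cut to aldehyde 1 and the acetylide 2.

## Alternatives that were turned down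

**Alternative 1:** Ring B is grown last instead of being brought in as an arene.
- Disconnection: the C5'–C4a' bond and the benzo ring B itself are cut. This leads back to A1, a 4-hydroxy-2,3-dimethoxycyclobutenone whose carbinol carbon carries an alkyne ending at C4'. The chain of A1 already holds the C2' tert-butyl ester and the finished ring A lactone.
- Key step: heating A1 triggers electrocyclic opening of the four-membered ring and reclosure onto the alkyne (Moore-type rearrangement), which gives the 2,3-dimethoxybenzoquinone A2.
- For: the oxygenation pattern of ring B is fixed by construction and the thermolysis is neutral. It never passes through a crowded alkylidene bis-lactone, and on that point it is stronger than the chosen route.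
- Against: A2 carries only four of the five ring B oxygens. The quinone C–H must still be oxygenated, the quinone reduced and the C2' ester lactonised. A1 must already hold all four stereocentres, which the benzannulation does nothing to set. C3' (α to an ester) and C3 (α to a lactone) are exposed to prolonged heating.
- Comparison: the chosen strategy makes both carbonyl carbons and fixes the C3/C3' relationship in three steps from an alkyne whose two centres come from one catalytic reaction. Reaching A1 alone would take more steps than the whole chosen route.

**Alternative 2:** Lactone A is closed by a carbene-catalysed annulation.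
- Disconnection: C3–C4 and O1–C2 of lactone A are cut, which gives aldehyde A3 (the ring B lactone with a CH2CHO group on C3') and the ring A o-quinone methide A4.
- Key step: a chiral triazolium-derived carbene catalyst converts A3 into its catalyst-bound enolate. This adds to A4, which is generated in the flask by loss of a sulfinate. C–C bond formation at C4 and acylation of the phenoxide close lactone A and give A5, the octa-O-methyl ether of the target.
- For: it is convergent, it forms C3 and C4 under catalyst control at the final oxidation level, and A5 is one demethylation from 20. No tetrasubstituted alkene has to be hydrogenated. On late-stage stereocontrol it is stronger than the chosen route.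
- Against: A3 needs its own asymmetric synthesis with C3' and C4' in place. C3' is α to the lactone carbonyl and can epimerise under the basic carbene conditions. The aryl lactone of A3 is an acyl donor toward the carbene, the base and the phenoxide of A4. The chiral catalyst meets a chiral, β-branched enolate, so a mismatched pairing is possible.
- Comparison: the chosen strategy offers in its place that both halves come from one reaction type with mirror-image ligands, and that C3 and C3' are set together by one syn addition.

**Alternative 3:** A tether steers a Friedel–Crafts closure at C4.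
- Disconnection: the C4–C4a bond is cut. In silyl ether A6 (drawn as its tert-butyldimethylsilyl ether) the ring A arene is tethered as a 3,5-dimethoxyphenyl ester to the carboxyl that will become C2'.
- Key step: a Lewis acid ionises the C4 silyl ether of A6 to a benzylic cation stabilised by the 4-methoxyphenyl group. The tethered ring attacks it, forming C4–C4a and the seven-membered aryl lactone A7. The ester at C3 and the aryl at C4 are trans on that ring, which corresponds to the C3/C4 relationship of 20.
- For: an intramolecular Friedel–Crafts closure onto a dimethoxyphenyl ring is more certain as an arylation than the intermolecular copper-catalysed arylations of the chosen route. The ring sets the relative configuration.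
- Against: A7 is only the ring A half. The lactone must then be transposed from the seven- to the six-membered ring. The CH2 group (future C3') has still to be joined to C4' with two further stereocentres, and lactone B has to be built. The absolute configuration rests on a C3 centre α to an ester.
- Comparison: the chosen route treats both halves at once and leaves no C3–C3' or C3'–C4' bond to be made under stereocontrol.

Key step: step 7

Assumption: whichever enantiomer of Ph-pybox delivers the (S) alkyne 6 is taken in step 2, and whichever delivers the (R) alkyne 8 in step 3. Compounds 2, 5, 7 and the molybdenum alkylidyne of step 6 are taken as purchasable.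

## Route

Step 1
Reactants: 1 4-methoxybenzaldehyde; 2 ethynylmagnesium bromide
Product: 4 rac-1-(4-methoxyphenyl)prop-2-yn-1-yl acetate, via bromomagnesium propargylic alkoxide 3 (not isolated)
Conditions: 2 (1.1 equiv), THF, 0 °C; then Ac2O (1.5 equiv), 0 °C → rt
Reagents that add atoms: acetic anhydride, CC(=O)OC(C)=O
Why: Grignard 1,2-addition to the aldehyde followed by O-acylation of the magnesium alkoxide in the same flask; the product can be racemic because step 2 and step 3 pass through a planar cation.

Step 2
Reactants: 4 rac-1-(4-methoxyphenyl)prop-2-yn-1-yl acetate; 5 1,3,5-trimethoxybenzene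
Product: 6 2-[(1S)-1-(4-methoxyphenyl)prop-2-yn-1-yl]-1,3,5-trimethoxybenzene
Conditions: CuOTf·½C6H6 (5 mol%), Ph-pybox (6 mol%, enantiomer chosen for the configuration of 6), iPr2NEt (1.2 equiv), 5 (3 equiv), CF3CH2OH, −20 → 0 °C
Reagents that add atoms: none
Why: Copper-catalysed asymmetric propargylic substitution of Friedel–Crafts type: monovalent copper and the amine form a copper acetylide, acetate leaves to give a copper allenylidene, and 5 attacks its γ-carbon. The pybox ligand shields one face of the planar cation, so both enantiomers of 4 converge on (S)-6; the three ring positions of 5 are equivalent and the weakly nucleophilic fluorinated alcohol is chosen so that the solvent does not compete with the arene.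

Step 3
Reactants: 4 rac-1-(4-methoxyphenyl)prop-2-yn-1-yl acetate; 7 pentamethoxybenzene
Product: 8 1-[(1R)-1-(4-methoxyphenyl)prop-2-yn-1-yl]-2,3,4,5,6-pentamethoxybenzene
Conditions: CuOTf·½C6H6 (10 mol%), Ph-pybox (12 mol%, enantiomer chosen for the configuration of 8), iPr2NEt (1.2 equiv), 7 (3 equiv), CF3CH2OH, 0 °C → rt
Reagents that add atoms: none
Why: The same copper allenylidene Friedel–Crafts reaction with the mirror-image ligand, so the arene enters from the opposite face and (R)-8 should result. Compound 7 has a single free ring position, which fixes the regiochemistry, but it is a weaker nucleophile than 5 and the step is run warmer with more catalyst.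

Step 4
Reactants: 6 2-[(1S)-1-(4-methoxyphenyl)prop-2-yn-1-yl]-1,3,5-trimethoxybenzene
Product: 10 2-[(1R)-1-(4-methoxyphenyl)but-2-yn-1-yl]-1,3,5-trimethoxybenzene, via lithium acetylide 9 (not isolated)
Conditions: n-BuLi (1.0 equiv), THF, −78 °C; MeI (3 equiv), −78 °C → rt
Reagents that add atoms: iodomethane, CI
Why: Deprotonation of the terminal alkyne, the kinetically most acidic C–H, and SN2 methylation of the acetylide; one equivalent of base at −78 °C should leave the doubly benzylic centre untouched. The descriptor changes from S to R only because the propynyl group outranks the anisyl group.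

Step 5
Reactants: 8 1-[(1R)-1-(4-methoxyphenyl)prop-2-yn-1-yl]-2,3,4,5,6-pentamethoxybenzene
Product: 12 1-[(1S)-1-(4-methoxyphenyl)but-2-yn-1-yl]-2,3,4,5,6-pentamethoxybenzene, via lithium acetylide 11 (not isolated)
Conditions: n-BuLi (1.0 equiv), THF, −78 °C; MeI (3 equiv), −78 °C → rt
Reagents that add atoms: iodomethane, CI
Why: Acetylide methylation as in step 4; the stereocentre is not involved and the descriptor change from R to S is again only formal.

Step 6
Reactants: 10 2-[(1R)-1-(4-methoxyphenyl)but-2-yn-1-yl]-1,3,5-trimethoxybenzene; 12 1-[(1S)-1-(4-methoxyphenyl)but-2-yn-1-yl]-2,3,4,5,6-pentamethoxybenzene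
Product: 13 (1R,4S)-1,4-bis(4-methoxyphenyl)-1-(2,4,6-trimethoxyphenyl)-4-(pentamethoxyphenyl)but-2-yne
Conditions: 10 (2.5 equiv), Mo(≡CC6H4OMe-4)(OSiPh3)3 (10 mol%), 5 Å MS, toluene, 60 °C
Reagents that add atoms: none
Why: Alkyne cross-metathesis through molybdacyclobutadienes; the sieves take up the but-2-yne and drive the equilibrium, and the excess of 10 should channel most of 12 into the cross product. The symmetric by-products carry a different number of methoxy groups, so they should separate on silica and can be returned to the equilibrium; neither stereocentre takes part.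

Step 7
Reactants: 13 (1R,4S)-1,4-bis(4-methoxyphenyl)-1-(2,4,6-trimethoxyphenyl)-4-(pentamethoxyphenyl)but-2-yne; 14 carbon dioxide (two molecules are taken up)
Product: 16 3-[(S)-(4-methoxyphenyl)(2,4,6-trimethoxyphenyl)methyl]-4-[(R)-(4-methoxyphenyl)(pentamethoxyphenyl)methyl]furan-2,5-dione, via (Z)-butenedioic diacid 15 (not isolated)
Conditions: Ni(acac)2 (10 mol%), 2,2'-bipyridine (10 mol%), Zn dust (3 equiv), MgBr2 (3 equiv), 4 Å MS, 14 (1 atm, excess), DMF, 80 °C; then 3 M HCl, 0 °C → rt
Reagents that add atoms: carbon dioxide (the second molecule of 14), O=C=O
Why: Zinc reduces Ni(acac)2/2,2'-bipyridine to a zerovalent nickel–bipyridine complex, which couples the alkyne of 13 with a first molecule of 14 by oxidative cyclisation to a five-membered oxanickelacycle containing divalent nickel; this forms C2–C3. MgBr2 opens the metallacycle as a magnesium carboxylate, zinc reduces the nickel centre, and the remaining alkenyl–nickel bond inserts a second molecule of 14 to form C2'–C3', after which reduction releases the (Z)-dicarboxylate and returns zerovalent nickel, so that the overall equation is 13 + 2 CO2 + Zn + MgBr2. Acidification gives diacid 15, whose carboxyl groups are held cis on a tetrasubstituted alkene and should close at once to the maleic anhydride ring of 16 by a 5-exo-trig acyl substitution with loss of water, which leaves both carbons and three of the four oxygens of the two carbon dioxide molecules in the product. The closest known reaction is the nickel-catalysed double carboxylation of internal dialkyl and aryl alkyl alkynes with carbon dioxide under the same zinc/MgBr2 conditions; an alkyne flanked by two diarylmethyl groups is untested, hence the raised catalyst loading. No stereocentre is formed: the element created is the alkene geometry, fixed as Z because both C–C bonds are made on the same side of the alkyne within the metallacycle and are then tied into the ring. The step needs double rather than single carboxylation and retention at C4 and C4'; the substrate has no O–H or terminal C–H to protonate the alkenyl–metal intermediate, both alkyne carbons are carboxylated so regiochemistry does not arise, and the medium holds no base able to remove the doubly benzylic protons. Once 16 exists those protons are vinylogously acidic, so the work-up is kept cold and acidic.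

Step 8
Reactants: 16 3-[(S)-(4-methoxyphenyl)(2,4,6-trimethoxyphenyl)methyl]-4-[(R)-(4-methoxyphenyl)(pentamethoxyphenyl)methyl]furan-2,5-dione
Product: 19 (3Z,4S,4'R)-5,5',6',7,7',8'-hexahydroxy-4,4'-bis(4-hydroxyphenyl)-[3,3'-bichromanylidene]-2,2'-dione, via decaphenol anhydride 17 (not isolated), via ring A lactone acid 18 (not isolated)
Conditions: BBr3 (25 equiv), CH2Cl2, −78 °C → rt; H2O, 0 °C; then TsOH (10 mol%), 4 Å MS, MeCN, 40 °C, under argon; crude product used directly
Reagents that add atoms: none
Why: Lewis-acid ether cleavage (bromide attacks the methyl of each boron-complexed aryl ether) frees all ten phenols; in 17 each benzo ring holds an ortho hydroxyl placed to close a six-membered ring onto an anhydride carbonyl, so 6-exo-trig acyl transfer opens the anhydride to a lactone acid such as 18, and acid-catalysed lactonisation with removal of water closes the second ring. Both benzo rings are symmetric about their point of attachment, so either ortho hydroxyl gives the same lactone; the alkene geometry of the anhydride is carried over into the (Z)-bis-lactone and no stereocentre is formed or touched.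

Step 9
Reactants: 19 (3Z,4S,4'R)-5,5',6',7,7',8'-hexahydroxy-4,4'-bis(4-hydroxyphenyl)-[3,3'-bichromanylidene]-2,2'-dione
Product: 20 (3R,3'S,4S,4'R)-5,5',6',7,7',8'-hexahydroxy-4,4'-bis(4-hydroxyphenyl)-[3,3'-bichromane]-2,2'-dione
Conditions: H2 (10 bar), 10% Pd/C, THF–AcOH (10:1), rt, degassed solvents
Reagents that add atoms: none
Why: Heterogeneous syn hydrogenation of an electron-poor, strained tetrasubstituted alkene: in 19 the two C4 hydrogens must lie near the alkene plane, which puts both 4-aryl groups pseudoaxial, and because C4 is S and C4' is R they stand on the same face. The catalyst can then reach only the opposite face, so both hydrogens should arrive there, setting C3 as R and C3' as S with each new C–H cis to its neighbouring C4–H. The pseudoaxial aryl groups also keep the C4–H bonds out of alignment with the π system, which disfavours migration of the alkene into a ring.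

## Compound list

1 | 4-methoxybenzaldehyde | COc1ccc(C=O)cc1 | starting material
2 | ethynylmagnesium bromide | C#C[Mg]Br | starting material
3 | bromomagnesium 1-(4-methoxyphenyl)prop-2-yn-1-olate (racemic) | COc1ccc(C(O[Mg]Br)C#C)cc1 | intermediate
4 | rac-1-(4-methoxyphenyl)prop-2-yn-1-yl acetate | COc1ccc(C(OC(C)=O)C#C)cc1 | intermediate
5 | 1,3,5-trimethoxybenzene | COc1cc(OC)cc(OC)c1 | starting material
6 | 2-[(1S)-1-(4-methoxyphenyl)prop-2-yn-1-yl]-1,3,5-trimethoxybenzene | COc1cc(OC)cc(OC)c1[C@H](c1ccc(OC)cc1)C#C | intermediate
7 | pentamethoxybenzene | COc1cc(OC)c(OC)c(OC)c1OC | starting material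
8 | 1-[(1R)-1-(4-methoxyphenyl)prop-2-yn-1-yl]-2,3,4,5,6-pentamethoxybenzene | COc1c(OC)c(OC)c(OC)c(OC)c1[C@@H](c1ccc(OC)cc1)C#C | intermediate
9 | lithium acetylide of 6 (configuration of 6 retained) | COc1cc(OC)cc(OC)c1[C@H](c1ccc(OC)cc1)C#C[Li] | intermediate
10 | 2-[(1R)-1-(4-methoxyphenyl)but-2-yn-1-yl]-1,3,5-trimethoxybenzene | COc1cc(OC)cc(OC)c1[C@H](c1ccc(OC)cc1)C#CC | intermediate
11 | lithium acetylide of 8 (configuration of 8 retained) | COc1c(OC)c(OC)c(OC)c(OC)c1[C@@H](c1ccc(OC)cc1)C#C[Li] | intermediate
12 | 1-[(1S)-1-(4-methoxyphenyl)but-2-yn-1-yl]-2,3,4,5,6-pentamethoxybenzene | COc1c(OC)c(OC)c(OC)c(OC)c1[C@@H](c1ccc(OC)cc1)C#CC | intermediate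
13 | (1R,4S)-1,4-bis(4-methoxyphenyl)-1-(2,4,6-trimethoxyphenyl)-4-(pentamethoxyphenyl)but-2-yne | COc1cc(OC)cc(OC)c1[C@H](c1ccc(OC)cc1)C#C[C@@H](c1c(OC)c(OC)c(OC)c(OC)c1OC)c1ccc(OC)cc1 | intermediate
14 | carbon dioxide | O=C=O | starting material
15 | (2Z)-2-[(S)-(4-methoxyphenyl)(2,4,6-trimethoxyphenyl)methyl]-3-[(R)-(4-methoxyphenyl)(pentamethoxyphenyl)methyl]but-2-enedioic acid | COc1cc(OC)cc(OC)c1[C@H](c1ccc(OC)cc1)/C(C(=O)O)=C(/C(=O)O)[C@@H](c1c(OC)c(OC)c(OC)c(OC)c1OC)c1ccc(OC)cc1 | intermediate
16 | 3-[(S)-(4-methoxyphenyl)(2,4,6-trimethoxyphenyl)methyl]-4-[(R)-(4-methoxyphenyl)(pentamethoxyphenyl)methyl]furan-2,5-dione | COc1cc(OC)cc(OC)c1[C@H](c1ccc(OC)cc1)C1=C([C@@H](c2c(OC)c(OC)c(OC)c(OC)c2OC)c2ccc(OC)cc2)C(=O)OC1=O | intermediate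
17 | 3-[(S)-(4-hydroxyphenyl)(2,4,6-trihydroxyphenyl)methyl]-4-[(R)-(4-hydroxyphenyl)(pentahydroxyphenyl)methyl]furan-2,5-dione | Oc1cc(O)cc(O)c1[C@H](c1ccc(O)cc1)C1=C([C@@H](c2c(O)c(O)c(O)c(O)c2O)c2ccc(O)cc2)C(=O)OC1=O | intermediate
18 | (2Z,3R)-2-[(4S)-5,7-dihydroxy-4-(4-hydroxyphenyl)-2-oxochroman-3-ylidene]-3-(4-hydroxyphenyl)-3-(pentahydroxyphenyl)propanoic acid | O=C1Oc2cc(O)cc(O)c2[C@H](c2ccc(O)cc2)/C1=C(/C(=O)O)[C@@H](c1c(O)c(O)c(O)c(O)c1O)c1ccc(O)cc1 | intermediate
19 | (3Z,4S,4'R)-5,5',6',7,7',8'-hexahydroxy-4,4'-bis(4-hydroxyphenyl)-[3,3'-bichromanylidene]-2,2'-dione | O=C1Oc2cc(O)cc(O)c2[C@H](c2ccc(O)cc2)/C1=C1/C(=O)Oc2c(O)c(O)c(O)c(O)c2[C@H]1c1ccc(O)cc1 | intermediate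
20 | (3R,3'S,4S,4'R)-5,5',6',7,7',8'-hexahydroxy-4,4'-bis(4-hydroxyphenyl)-[3,3'-bichromane]-2,2'-dione | O=C1Oc2cc(O)cc(O)c2[C@H](c2ccc(O)cc2)[C@@H]1[C@H]1C(=O)Oc2c(O)c(O)c(O)c(O)c2[C@H]1c1ccc(O)cc1 | target

## Step count and least certain steps

Total step count: 9. Longest linear sequence: 7 steps (steps 1, 2, 4, 6, 7, 8, 9).

**Step 7 (key step).** The alkyne carries a diarylmethyl group with a 2,6-dimethoxyaryl ring on each side, so it may bind zerovalent nickel too weakly for the oxidative cyclisation. The reaction may also stop after one carboxylation if the alkenyl–metal intermediate is protonated before the second molecule of 14 inserts. Fallback: from 13, syn diboration (Pt(PPh3)4, B2pin2, DMF, 80 °C) gives the (Z)-1,2-bis(pinacolboryl)alkene F1. Copper-catalysed carboxylation of both alkenyl–boron bonds with two molecules of 14 ([(IPr)CuCl], IPr = 1,3-bis(2,6-diisopropylphenyl)imidazol-2-ylidene; KOMe, THF, 70 °C; cold HCl) then gives diacid 15, which closes to 16. The route is rejoined at 16.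

**Step 8.** Three processes threaten this step.
- The second lactone closure may stall or reverse. The Z bis-lactone is strained, since its two carbonyl groups and its two C4 substituents face each other, and the free carboxyl of 18 can re-form the anhydride and expel the phenol.
- The alkene may move into a ring to give a 4-arylcoumarin, with loss of a C4 centre, or may invert to E by reversible conjugate addition of bromide.
- The acid may cleave the electron-rich rings from C4/C4'.

Fallback: the crude product of the demethylation of 16 is left to settle to the mono-lactone acid 18, since the phenol opens the anhydride without a catalyst, and is hydrogenated without the second closure (H2, Pd/C, THF–AcOH). The single ring A lactone of 18 still holds its aryl group pseudoaxial, and syn addition sets C3 and C3' together, giving the saturated lactone acid F2. Its now unstrained ring B lactone is closed with TsOH to give 20, so the fallback runs from 16 to 20.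

**Step 9.** The tetrasubstituted alkene may be reduced slowly, which gives palladium hydride time to move the double bond into a ring, or forcing conditions may begin to reduce the electron-rich arenes. Fallback: diimide generated from potassium azodicarboxylate (KO2CN=NCO2K) and AcOH in dioxane transfers both hydrogens in a concerted syn fashion to the strained, maleate-like alkene of 19 from the same open face. No metal hydride is involved. The fallback runs from 19 to 20 and makes no new compound.

**Step 6.** The cross-coupling is statistical, and the branched, doubly arylated propargylic carbons may slow formation of the metallacycle until catalyst decay competes. Fallback: acetylide 9, generated from 6 with n-BuLi, is added to aldehyde 1 to give the propargylic alcohol F3 as both carbinol epimers. Acid-catalysed propargylic Friedel–Crafts arylation with 7 (TfOH 5 mol%, CH2Cl2, 0 °C) then gives 13 together with its epimer at the new centre, the (1R,4R) diastereomer F4, which is removed by preparative HPLC. This fallback sets out from 6, bypasses steps 3 and 5 and rejoins at 13.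

**Step 3 (and, to a lesser degree, step 2).** Capture of the copper allenylidene by a neutral polymethoxybenzene is slower than by the indoles, phenols and anilines usually used. Decomposition of the cation or capture by the solvent may therefore compete, and the enantioselectivity may fall at the higher temperature. Fallback: 7 is lithiated (n-BuLi, THF, 0 °C) and added to 1 to give (4-methoxyphenyl)(pentamethoxyphenyl)methanol F5. Ionisation with BF3·OEt2 in the presence of K[MeC≡CBF3] gives the racemic alkyne F6, which is resolved by preparative chiral HPLC. The fallback sets out from 7 and 1 and rejoins the route at 12, so steps 3 and 5 are not needed.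

## Further compounds

F1 | step 7 | (Z)-1,2-bis(pinacolboryl)alkene from syn diboration of 13, both centres unchanged | COc1cc(OC)cc(OC)c1[C@H](c1ccc(OC)cc1)/C(B1OC(C)(C)C(C)(C)O1)=C(/B1OC(C)(C)C(C)(C)O1)[C@@H](c1c(OC)c(OC)c(OC)c(OC)c1OC)c1ccc(OC)cc1
F2 | step 8 | (2S,3R)-2-[(3R,4S)-5,7-dihydroxy-4-(4-hydroxyphenyl)-2-oxochroman-3-yl]-3-(4-hydroxyphenyl)-3-(pentahydroxyphenyl)propanoic acid | O=C1Oc2cc(O)cc(O)c2[C@H](c2ccc(O)cc2)[C@@H]1[C@@H](C(=O)O)[C@@H](c1c(O)c(O)c(O)c(O)c1O)c1ccc(O)cc1
F0 | step 9 | none | none
F3 | step 6 | (4R)-1,4-bis(4-methoxyphenyl)-4-(2,4,6-trimethoxyphenyl)but-2-yn-1-ol, both C1 epimers | COc1cc(OC)cc(OC)c1[C@H](c1ccc(OC)cc1)C#CC(O)c1ccc(OC)cc1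
F4 | step 6 | (1R,4R)-1,4-bis(4-methoxyphenyl)-1-(2,4,6-trimethoxyphenyl)-4-(pentamethoxyphenyl)but-2-yne | COc1cc(OC)cc(OC)c1[C@H](c1ccc(OC)cc1)C#C[C@H](c1c(OC)c(OC)c(OC)c(OC)c1OC)c1ccc(OC)cc1
F5 | step 3 | (4-methoxyphenyl)(pentamethoxyphenyl)methanol, racemic | COc1ccc(C(O)c2c(OC)c(OC)c(OC)c(OC)c2OC)cc1
F6 | step 3 | rac-1-[1-(4-methoxyphenyl)but-2-yn-1-yl]-2,3,4,5,6-pentamethoxybenzene | COc1c(OC)c(OC)c(OC)c(OC)c1C(c1ccc(OC)cc1)C#CC
A1 | alternative 1 | 4-alkynyl-4-hydroxy-2,3-dimethoxycyclobut-2-en-1-one carrying the C4' chain with the C2' tert-butyl ester and the ring A lactone | COC1=C(OC)C(O)(C#C[C@H]([C@H](C(=O)OC(C)(C)C)[C@@H]2C(=O)Oc3cc(OC)cc(OC)c3[C@@H]2c2ccc(OC)cc2)c2ccc(OC)cc2)C1=O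
A2 | alternative 1 | 2,3-dimethoxy-1,4-benzoquinone bearing the C4' side chain (ring B at the quinone level) | COC1=C(OC)C(=O)C([C@H]([C@H](C(=O)OC(C)(C)C)[C@@H]2C(=O)Oc3cc(OC)cc(OC)c3[C@@H]2c2ccc(OC)cc2)c2ccc(OC)cc2)=CC1=O
A3 | alternative 2 | 2-[(3R,4R)-5,6,7,8-tetramethoxy-4-(4-methoxyphenyl)-2-oxochroman-3-yl]acetaldehyde | O=CC[C@H]1C(=O)Oc2c(OC)c(OC)c(OC)c(OC)c2[C@H]1c1ccc(OC)cc1
A4 | alternative 2 | 3,5-dimethoxy-6-[(4-methoxyphenyl)methylidene]cyclohexa-2,4-dien-1-one (ring A o-quinone methide) | O=C1C=C(OC)C=C(OC)C1=Cc1ccc(OC)cc1
A5 | alternative 2 | octa-O-methyl ether of the target | O=C1Oc2cc(OC)cc(OC)c2[C@H](c2ccc(OC)cc2)[C@@H]1[C@H]1C(=O)Oc2c(OC)c(OC)c(OC)c(OC)c2[C@H]1c1ccc(OC)cc1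
A6 | alternative 3 | 4-(3,5-dimethoxyphenyl) 1-methyl 2-[(tert-butyldimethylsilyloxy)(4-methoxyphenyl)methyl]butanedioate | COC(=O)[C@@H](CC(=O)Oc1cc(OC)cc(OC)c1)C(O[Si](C)(C)C(C)(C)C)c1ccc(OC)cc1
A7 | alternative 3 | methyl trans-6,8-dimethoxy-5-(4-methoxyphenyl)-2-oxo-2,3,4,5-tetrahydro-1-benzoxepine-4-carboxylate | COC(=O)[C@H]1CC(=O)Oc2cc(OC)cc(OC)c2[C@@H]1c1ccc(OC)cc1
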